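Set beside noon, charged in one go, midnight made its Yx later, and I asked what would have to be true of the numbers for that lateness to gain nothing.

| setting | larch | elm | maple | midnight | noon | winter | summer |
|---|---|---|---|---|---|---|---|
| Lx | 0.20 M | 0.28 M | 0.44 M | 0.20 M | 0.20 M | 0.20 M | 0.20 M (fed, over 6.40 min) |
| Wy | 0.20 M | 0.20 M | 0.20 M | 0.200 M (fed, over 6.40 min) | 0.200 M | 0.200 M | 0.200 M |
| remark | run made earlier | run made earlier | run made earlier | all but Wy at the start; Wy goes in evenly over 6.40 min, the run ends at 8.0 min | a closed flask charged with all of it at once and left for 8.0 min | a single well-mixed tank run continuously and read at steady state, 8.0 min in it on average | all but Lx at the start; Lx goes in evenly over 6.40 min, the run ends at 8.0 min |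
| time |  |  |  | 8.0 min | 8.0 min |  | 8.0 min |

- larch (time / min: Yx / %, Qe / %): 1.33: 54.8, 9.4; 2.50: 40.5, 11.6; 4.00: 29.0, 12.1; 5.00: 24.1, 12.5
- elm (time / min: Yx / %, Qe / %): 2.50: 32.9, 5.4; 5.00: 19.2, 3.8; 8.00: 12.2, 5.2; 10.0: 10.4, 4.5
- maple (time / min: Yx / %, Qe / %): 0.833: 33.8, 1.6; 2.00: 23.8, 1.7; 4.00: 17.4, 1.3; 10.0: 8.0, 0.8

(standard deviation of a reading: 0.5 percentage points)

- the stated concentrations are those of everything mixed, before any reaction; amounts are the same in each set-up
- the feed brings no volume worth counting
- the earlier runs were made in a closed, stirred flask

- order of the set-ups by the share of Yx in all that became Yx or Qe or WuYx, at the outlet or at the end, highest first (midnight / noon / winter / summer)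
- share of Yx in all that became Yx or Qe or WuYx, at the outlet or at the end, midnight
- share of Yx in all that became Yx or Qe or WuYx, at the outlet or at the end, noon
- share of Yx in all that became Yx or Qe or WuYx, at the outlet or at the end, winter
- share of Yx in all that became Yx or Qe or WuYx, at the outlet or at the end, summer

In larch, which has noon's charges, [Yx] fell from 40.5% at 2.50 min to 24.1% at 5.00 min, a fall of 16 percentage points, while [Qe] rose by 0.9 points, so I took that Yx to be passing into WuYx. Treating the fall as first-order, as an approximation, I read 11.1 min from these two readings, with their scatter, as the decade time of Yx, the minutes in which it loses one power of ten. I took the share of Yx among the products to be the part that survives, so that its logarithm falls by age over decade time. Noon's Yx, which I counted as 8.00 min old, loses 0.721 of a power of ten, which by this reckoning leaves 19.0%. In midnight I took Wy to react as it entered, since larch already held 64.2% as Yx and Qe at 1.33 min, which is sooner than the 6.40 min of the feed. Its Yx is then on average 4.80 min old, younger than noon's, and loses 0.432 of a power of ten, which by this reckoning leaves 36.9%. For the opposite outcome, midnight would need a further loss of 0.289 of a power of ten, and I committed to midnight above noon.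

The forecast gave midnight 43%, noon 16%, winter 32% and summer 27%, in the order midnight > winter > summer > noon, holding for midnight that “little Qe forms and the late finish limits loss”. The flask gave midnight 37.2%, noon 16.8%, winter 32.7% and summer 20.5%, in the order midnight > winter > summer > noon.

    Wu + Yx → WuYx (k = 0.0324 /M/s)
    Yx + Wy → Wu + Qe (k = 0.0579 /M/s)
    Lx + Wy → Wu + Yx (k = 0.451 /M/s)

Midnight's 37.2% stood against my 36.9%, with Wy, the limiting reagent, at 2.0% of its charge. The neighbouring flask was midnight with 0.50 M of Lx, its Wy fed in the same way, so I gave its Yx the same age of 4.80 min and, as an assumption, the same decade time of 11.1 min, which by this reckoning again leaves 36.9%. That flask gave 41.5%, and it ended with 21.9% of its Lx charge as WuYx and 61% still unbound as Lx.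

The runs stem from a simulated flask for substances that don't exist; noise was put on by code.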